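**Plan**
Retrosynthesis: the quinone is traced to its hydroquinone bis(methoxymethyl) ether. Both indole C2–C(CH3)2(CH=CH2) bonds are then cut together, and last the two indole C3–core bonds.
Forward: no ring is built. Indole is attached twice through C3 to 2,5-dichloro-1,4-benzoquinone, both chlorides are exchanged for methoxy, and the quinone is reduced and masked.
Enabling feature: in this bis(indol-3-yl)arene each pyrrole ring keeps N1–H and C2–H, while C3 is blocked by the fully substituted benzene ring. Cl+ at C3 therefore gives a 3H-indole whose C2=N1 imine accepts an allylborane at C2.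
B-Prenyl-9-BBN (from 3-methylbuta-1,2-diene and 9-BBN-H) delivers its tertiary terminus to both C2 atoms, so the crowded quaternary carbons arrive only after the C3–aryl bonds exist.
Acidic removal of the two acetals and mild oxidation restore the quinone.
Stereochemistry: the target has no stereocentre, and the sp3 C2 and C3 centres of the key step are transient.

Key step: step 7

Assumption: the target is drawn without axial descriptors, so hindered rotation about the two indole C3–core bonds (possible syn and anti rotamers from 15 onward) is not treated as a stereochemical element.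

**Step 1**
Reactants: 1 1H-indole; 2 2,5-dichloro-1,4-benzoquinone
Product: 4 2,5-dichloro-3-(1H-indol-3-yl)-1,4-benzoquinone, via indolyl-dichlorohydroquinone 3 (not isolated)
Conditions: conc. HCl (cat.), THF, rt; then DDQ, rt
Reagents that add atoms: none
Why: The acid-activated quinone undergoes a Friedel–Crafts-type conjugate (Michael) addition of the nucleophilic indole C3 at a C–H carbon, the adduct tautomerises to hydroquinone 3, and DDQ dehydrogenates it, which is the standard entry to 3-indolylquinones.

**Step 2**
Reactants: 4 2,5-dichloro-3-(1H-indol-3-yl)-1,4-benzoquinone; 1 1H-indole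
Product: 6 2,5-dichloro-3,6-di(1H-indol-3-yl)-1,4-benzoquinone, via bis(indolyl)dichlorohydroquinone 5 (not isolated)
Conditions: AcOH, 80 °C; concentrate; then DDQ, THF, rt
Reagents that add atoms: none
Why: The same acid-promoted conjugate addition and dehydrogenation takes place at the only C–H carbon left in 4, and unhindered indole should be nucleophilic enough for this donor-deactivated quinone.

**Step 3**
Reactants: 6 2,5-dichloro-3,6-di(1H-indol-3-yl)-1,4-benzoquinone
Product: 7 2,5-dimethoxy-3,6-di(1H-indol-3-yl)-1,4-benzoquinone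
Conditions: NaOMe (excess), dry MeOH–THF, 0 → 50 °C
Reagents that add atoms: NaOMe, [Na+].[O-]C
Why: Each C–Cl carbon is the β-position of a vinylogous acid chloride, so methoxide replaces chloride by addition–elimination (nucleophilic vinylic substitution on a haloquinone), and in water-free methanol any further exchange on the product is degenerate.

**Step 4**
Reactants: 7 2,5-dimethoxy-3,6-di(1H-indol-3-yl)-1,4-benzoquinone
Product: 8 2,5-dimethoxy-3,6-di(1H-indol-3-yl)benzene-1,4-diol
Conditions: Na2S2O4, THF–H2O, rt, Ar; extractive work-up under Ar, used at once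
Reagents that add atoms: none
Why: Dithionite reduction of a 1,4-benzoquinone to its hydroquinone is fast in aqueous THF and touches neither the indoles nor the methyl ethers.

**Step 5**
Reactants: 8 2,5-dimethoxy-3,6-di(1H-indol-3-yl)benzene-1,4-diol
Product: 9 3,3'-[2,5-dimethoxy-3,6-bis(methoxymethoxy)-1,4-phenylene]bis(1H-indole)
Conditions: MOMCl, i-Pr2NEt, CH2Cl2, 0 °C → rt, Ar
Reagents that add atoms: chloromethyl methyl ether (MOMCl), COCCl
Why: This Williamson-type O-alkylation with the small, highly reactive chloromethyl ether needs only an amine base, which activates the phenols but not the far less acidic indole N–H, so both nitrogen atoms stay free for the key step.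

**Step 6**
Reactants: 10 3-methylbuta-1,2-diene; 11 9-borabicyclo[3.3.1]nonane (9-BBN-H)
Product: 12 9-(3-methylbut-2-en-1-yl)-9-borabicyclo[3.3.1]nonane (B-prenyl-9-BBN)
Conditions: THF, 0 °C → rt, Ar; solution used as such
Reagents that add atoms: none
Why: Hydroboration of the 1,1-disubstituted allene places boron on the unsubstituted terminal carbon and hydrogen on the central one, and any tertiary allyl isomer would drain into the primary prenylborane by the fast 1,3-boron shift.

**Step 7**
Reactants: 9 3,3'-[2,5-dimethoxy-3,6-bis(methoxymethoxy)-1,4-phenylene]bis(1H-indole); 12 B-prenyl-9-BBN (two molecules are incorporated)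
Product: 15 3,3'-[2,5-dimethoxy-3,6-bis(methoxymethoxy)-1,4-phenylene]bis[2-(2-methylbut-3-en-2-yl)-1H-indole], via bis(3-chloro-3H-indole) 13 (not isolated), via bis(N-boryl-3-chloroindoline) 14 (not isolated)
Conditions: t-BuOCl (2.2 equiv), Et3N (3 equiv), THF, −78 °C; then 12 (5 equiv) in THF, −78 °C → rt; aq. K2CO3
Reagents that add atoms: none
Why: t-BuOCl delivers Cl+ to C3 of each indole (directly or by way of the N-chloroindole), and because C3 already bears the aryl group the ring cannot regain aromaticity by proton loss and persists at −78 °C as the 3-chloro-3H-indole 13 with a C2=N1 imine. Borane 12 binds the imine nitrogen and transfers its allyl unit through a closed six-membered chair-like transition state with allylic transposition, so the dimethyl-substituted terminus bonds to C2 and gives the N-boryl-3-chloroindoline 14. On warming, chloride leaves the doubly benzylic C3 with assistance from the ortho nitrogen through the benzo ring, Et3N removes the C2 proton, and aqueous work-up cleaves the N–B bond to give 15. The closest known reaction type is the reverse prenylation of 3-substituted indoles through 3-chloroindolenines and B-prenyl-9-BBN, which is an imine allylboration. No ring is closed, and the C2 and C3 stereocentres of 13 and 14 vanish on rearomatisation, so no stereocontrol is needed. The selectivities needed are tertiary over primary allyl terminus, fixed by the cyclic transition state, and chlorination of the indoles instead of the core, secured because the central benzene ring carries no hydrogen and the enamine-like C2=C3 bond of each N–H indole is the most nucleophilic site.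

**Step 8**
Reactants: 15 3,3'-[2,5-dimethoxy-3,6-bis(methoxymethoxy)-1,4-phenylene]bis[2-(2-methylbut-3-en-2-yl)-1H-indole]
Product: 17 2,5-dimethoxy-3,6-bis[2-(2-methylbut-3-en-2-yl)-1H-indol-3-yl]-1,4-benzoquinone, via free hydroquinone 16 (not isolated)
Conditions: conc. HCl (cat.), MeOH–THF, 45 °C, Ar; then FeCl3 (2.2 equiv), 0 °C → rt
Reagents that add atoms: none
Why: Acid-catalysed acetal exchange with methanol removes the aryl methoxymethyl ethers under conditions too mild to protonate the monosubstituted alkenes, and the very electron-rich hydroquinone 16 should then be oxidised by two equivalents of the one-electron oxidant FeCl3 well before the indoles react.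

**Compound list**
1 | 1H-indole | c1ccc2[nH]ccc2c1 | starting material
2 | 2,5-dichloro-1,4-benzoquinone | O=C1C=C(Cl)C(=O)C=C1Cl | starting material
3 | 2,5-dichloro-3-(1H-indol-3-yl)benzene-1,4-diol | Oc1cc(Cl)c(O)c(-c2c[nH]c3ccccc23)c1Cl | intermediate
4 | 2,5-dichloro-3-(1H-indol-3-yl)-1,4-benzoquinone | O=C1C=C(Cl)C(=O)C(c2c[nH]c3ccccc23)=C1Cl | intermediate
5 | 2,5-dichloro-3,6-di(1H-indol-3-yl)benzene-1,4-diol | Oc1c(Cl)c(-c2c[nH]c3ccccc23)c(O)c(Cl)c1-c1c[nH]c2ccccc12 | intermediate
6 | 2,5-dichloro-3,6-di(1H-indol-3-yl)-1,4-benzoquinone | O=C1C(Cl)=C(c2c[nH]c3ccccc23)C(=O)C(Cl)=C1c1c[nH]c2ccccc12 | intermediate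
7 | 2,5-dimethoxy-3,6-di(1H-indol-3-yl)-1,4-benzoquinone | COC1=C(c2c[nH]c3ccccc23)C(=O)C(OC)=C(c2c[nH]c3ccccc23)C1=O | intermediate
8 | 2,5-dimethoxy-3,6-di(1H-indol-3-yl)benzene-1,4-diol | COc1c(O)c(-c2c[nH]c3ccccc23)c(OC)c(O)c1-c1c[nH]c2ccccc12 | intermediate
9 | 3,3'-[2,5-dimethoxy-3,6-bis(methoxymethoxy)-1,4-phenylene]bis(1H-indole) | COCOc1c(-c2c[nH]c3ccccc23)c(OC)c(OCOC)c(-c2c[nH]c3ccccc23)c1OC | intermediate
10 | 3-methylbuta-1,2-diene | C=C=C(C)C | starting material
11 | 9-borabicyclo[3.3.1]nonane (9-BBN-H, sold as the dimer or as a THF solution; monomer drawn) | B1C2CCCC1CCC2 | starting material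
12 | 9-(3-methylbut-2-en-1-yl)-9-borabicyclo[3.3.1]nonane (B-prenyl-9-BBN) | CC(C)=CCB1C2CCCC1CCC2 | intermediate
13 | 3,3'-[2,5-dimethoxy-3,6-bis(methoxymethoxy)-1,4-phenylene]bis(3-chloro-3H-indole), mixture of diastereomers of no consequence | COCOc1c(C2(Cl)C=Nc3ccccc23)c(OC)c(OCOC)c(C2(Cl)C=Nc3ccccc23)c1OC | intermediate
14 | 3,3'-[2,5-dimethoxy-3,6-bis(methoxymethoxy)-1,4-phenylene]bis[1-(9-borabicyclo[3.3.1]nonan-9-yl)-3-chloro-2-(2-methylbut-3-en-2-yl)-2,3-dihydro-1H-indole], mixture of diastereomers of no consequence | COCOc1c(C2(Cl)C(C(C)(C)C=C)N(B4C5CCCC4CCC5)c3ccccc23)c(OC)c(OCOC)c(C2(Cl)C(C(C)(C)C=C)N(B4C5CCCC4CCC5)c3ccccc23)c1OC | intermediate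
15 | 3,3'-[2,5-dimethoxy-3,6-bis(methoxymethoxy)-1,4-phenylene]bis[2-(2-methylbut-3-en-2-yl)-1H-indole] | COCOc1c(-c2c(C(C)(C)C=C)[nH]c3ccccc23)c(OC)c(OCOC)c(-c2c(C(C)(C)C=C)[nH]c3ccccc23)c1OC | intermediate
16 | 2,5-dimethoxy-3,6-bis[2-(2-methylbut-3-en-2-yl)-1H-indol-3-yl]benzene-1,4-diol | COc1c(O)c(-c2c(C(C)(C)C=C)[nH]c3ccccc23)c(OC)c(O)c1-c1c(C(C)(C)C=C)[nH]c2ccccc12 | intermediate
17 | 2,5-dimethoxy-3,6-bis[2-(2-methylbut-3-en-2-yl)-1H-indol-3-yl]-1,4-benzoquinone | C=CC(C)(C)c1[nH]c2ccccc2c1C1=C(OC)C(=O)C(c2c(C(C)(C)C=C)[nH]c3ccccc23)=C(OC)C1=O | target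

Total step count: 8. Longest linear sequence: 7 (steps 1, 2, 3, 4, 5, 7, 8). Step 6 is a one-step side branch.

**Steps most likely to fail**

**Step 7.**
- Risk: chlorination may stray to the electron-rich tetraalkoxybenzene core (ipso attack, oxidative loss of an acetal). Chloride may migrate from C3 to C2 before the borane arrives. The second allyl transfer may stall beside the di-ortho-substituted aryl group. The t-BuOH formed in the chlorination also consumes borane, hence the excess of 12.
- Fallback: the quaternary carbon is brought in with the indole instead of after the coupling. The sequence sets out from 2 and comes back at 17.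
- o-Toluidine is acylated with 2,2-dimethylbut-3-enoyl chloride to N-(2-methylphenyl)-2,2-dimethylbut-3-enamide F1. n-BuLi in THF should close this to 2-(2-methylbut-3-en-2-yl)-1H-indole F2 (Madelung indole synthesis in its organolithium variant).
- HCl-promoted conjugate addition of F2 to 2 gives 2,5-dichloro-3-[2-(2-methylbut-3-en-2-yl)-1H-indol-3-yl]benzene-1,4-diol F3. DDQ turns it into 2,5-dichloro-3-[2-(2-methylbut-3-en-2-yl)-1H-indol-3-yl]-1,4-benzoquinone F4.
- A second portion of F2 in hot AcOH adds to give 2,5-dichloro-3,6-bis[2-(2-methylbut-3-en-2-yl)-1H-indol-3-yl]benzene-1,4-diol F5. DDQ then gives 2,5-dichloro-3,6-bis[2-(2-methylbut-3-en-2-yl)-1H-indol-3-yl]-1,4-benzoquinone F6.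
- NaOMe in dry MeOH, as in step 3, exchanges both chlorides and leads directly to 17.

**Step 2.**
- Risk: the donor-substituted quinone 4 is a weak acceptor, so addition may be slower than acid-induced oligomerisation of indole. Indole may also displace chloride instead of attacking the C–H carbon.
- Fallback: both C3–core bonds are made by base-mediated substitution in place of acid-mediated addition and reoxidation. The sequence sets out from 1 and comes back at 7.
- Two equivalents of 1, tetrabromo-1,4-benzoquinone and Cs2CO3 in MeCN should give 2,5-dibromo-3,6-di(1H-indol-3-yl)-1,4-benzoquinone F7 by twofold addition–elimination with no redox step. NaOMe in dry MeOH–THF then exchanges the two remaining bromides to give 7.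

**Step 3.**
- Risk: deprotonation of the quinone-conjugated N–H groups may slow the second exchange. Traces of hydroxide may also cleave the vinylogous ester as it forms.
- Fallback: hydrolysis is made the aim and the methyl groups are put on afterwards. The sequence sets out from 6 and comes back at 7.
- Aqueous NaOH in refluxing MeOH converts 6 into 2,5-dihydroxy-3,6-di(1H-indol-3-yl)-1,4-benzoquinone F8. Its two acidic enol OH groups (vinylogous carboxylic acids) are methylated with Me3SiCHN2 in toluene–MeOH, a reagent that leaves the indole N–H alone.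

**Further compounds**
F1 | step 7 | N-(2-methylphenyl)-2,2-dimethylbut-3-enamide | C=CC(C)(C)C(=O)Nc1ccccc1C
F2 | step 7 | 2-(2-methylbut-3-en-2-yl)-1H-indole | C=CC(C)(C)c1cc2ccccc2[nH]1
F3 | step 7 | 2,5-dichloro-3-[2-(2-methylbut-3-en-2-yl)-1H-indol-3-yl]benzene-1,4-diol | Oc1cc(Cl)c(O)c(-c2c(C(C)(C)C=C)[nH]c3ccccc23)c1Cl
F4 | step 7 | 2,5-dichloro-3-[2-(2-methylbut-3-en-2-yl)-1H-indol-3-yl]-1,4-benzoquinone | O=C1C=C(Cl)C(=O)C(c2c(C(C)(C)C=C)[nH]c3ccccc23)=C1Cl
F5 | step 7 | 2,5-dichloro-3,6-bis[2-(2-methylbut-3-en-2-yl)-1H-indol-3-yl]benzene-1,4-diol | Oc1c(Cl)c(-c2c(C(C)(C)C=C)[nH]c3ccccc23)c(O)c(Cl)c1-c1c(C(C)(C)C=C)[nH]c2ccccc12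
F6 | step 7 | 2,5-dichloro-3,6-bis[2-(2-methylbut-3-en-2-yl)-1H-indol-3-yl]-1,4-benzoquinone | O=C1C(Cl)=C(c2c(C(C)(C)C=C)[nH]c3ccccc23)C(=O)C(Cl)=C1c1c(C(C)(C)C=C)[nH]c2ccccc12
F7 | step 2 | 2,5-dibromo-3,6-di(1H-indol-3-yl)-1,4-benzoquinone | O=C1C(Br)=C(c2c[nH]c3ccccc23)C(=O)C(Br)=C1c1c[nH]c2ccccc12
F8 | step 3 | 2,5-dihydroxy-3,6-di(1H-indol-3-yl)-1,4-benzoquinone | O=C1C(O)=C(c2c[nH]c3ccccc23)C(=O)C(O)=C1c1c[nH]c2ccccc12
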